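**Plan**

1. Numbering: target chain C1 (lactone C=O) to C12 (CH3); the tetrahydrofuran is O–C7–C8–C9–C10. Cuts: the lactone acyl C–O and C2=C3 (acid lactonisation, Z-olefination of a C3 aldehyde); the cinnamate acyl C–O and its alkene (aryl propiolate, semi-hydrogenation); then the tetrahydrofuran at C8–C9 and O–C10 together.
2. Enabling feature: ring carbon C10 and exocyclic C11 carry vicinal threo oxygens (ring O, ester O), and O7 sits three carbons from C10. This is the pattern left by 5-exo opening of a cis C10–C11 epoxide by O7. C8 is the ring CH2 next to the O7-bearing C7, so a β-oxido sulfonyl carbanion (C8) and an epoxy triflate (C9–C12) can close both bonds in one pot.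
3. Forward: D-galactal → open-chain hydroxy sulfone (C3–C8, C3 masked as vinyl); but-2-yn-1-ol → cis-epoxy triflate; one-pot C-alkylation/epoxide opening builds the tetrahydrofuran and joins the halves; sulfone removed; alkene → aldehyde → (Z)-enoate; C11 ester; alkyne → (Z)-alkene; acid removes the acetonide and closes the dihydropyranone last.
4. Stereochemistry: C5, C6, C7 come from C3, C4, C5 of D-galactal; C10 by inversion of the epoxide carbon (gives the 2,5-cis ring); C11 and the cis-epoxide from Sharpless epoxidation of the (Z)-allylic alcohol; the two (Z)-alkenes from Still–Gennari olefination and Lindlar reduction.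

Key step: step 9

**Route**

Step 1
Reactants: 1 D-galactal
Product: 2 6-O-(p-tolylsulfonyl)-D-galactal
Conditions: TsCl (1.05 equiv), pyridine, CH2Cl2, −10 → 0 °C
Reagents that add atoms: p-toluenesulfonyl chloride, Cc1ccc(cc1)S(=O)(=O)Cl
Why: The primary 6-OH should be sulfonylated much faster than the two secondary hydroxyls (selective O-sulfonylation); no stereocentre is touched.

Step 2
Reactants: 2 6-O-(p-tolylsulfonyl)-D-galactal
Product: 3 3,4-O-isopropylidene-6-O-(p-tolylsulfonyl)-D-galactal
Conditions: 2,2-dimethoxypropane, PPTS (cat.), acetone, rt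
Reagents that add atoms: 2,2-dimethoxypropane, COC(C)(C)OC
Why: Acid-catalysed transacetalisation closes the dioxolane on the cis-3,4-diol (acetonide formation); PPTS is too weak to add methanol to the enol ether.

Step 3
Reactants: 3 3,4-O-isopropylidene-6-O-(p-tolylsulfonyl)-D-galactal
Product: 4 6-deoxy-3,4-O-isopropylidene-6-(phenylsulfonyl)-D-galactal
Conditions: PhSO2Na (3 equiv), NaI (0.2 equiv), DMF, 90 °C
Reagents that add atoms: sodium benzenesulfinate, [Na+].[O-]S(=O)c1ccccc1
Why: SN2 displacement of the primary tosylate by the sulfur of the sulfinate, helped by iodide (Finkelstein) catalysis, installs the sulfonyl group that will acidify C8.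

Step 4
Reactants: 4 6-deoxy-3,4-O-isopropylidene-6-(phenylsulfonyl)-D-galactal
Product: 5 2,6-dideoxy-3,4-O-isopropylidene-6-(phenylsulfonyl)-D-lyxo-hexopyranose (anomer mixture)
Conditions: Ph3P·HBr (0.05 equiv), THF/H2O (10:1), rt
Reagents that add atoms: water, O
Why: Protonation of the enol ether at C2 and capture of the oxocarbenium ion by water (Markovnikov hydration of a glycal, no allylic rearrangement) gives the 2-deoxy lactol; the weakly acidic salt should spare the dioxolane.

Step 5
Reactants: 5 2,6-dideoxy-3,4-O-isopropylidene-6-(phenylsulfonyl)-D-lyxo-hexopyranose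
Product: 6 (1S)-1-[(4S,5R)-2,2-dimethyl-5-(prop-2-en-1-yl)-1,3-dioxolan-4-yl]-2-(phenylsulfonyl)ethan-1-ol
Conditions: Ph3PCH3Br (3.0 equiv), KOt-Bu (2.9 equiv), THF, 0 °C; then 5, 0 °C → rt
Reagents that add atoms: methyltriphenylphosphonium bromide, C[P+](c1ccccc1)(c1ccccc1)c1ccccc1.[Br-]
Why: Wittig methylenation of the open-chain aldehyde tautomer frees the former ring oxygen as the C7 hydroxyl and masks C3 as a vinyl group; the ylide is not basic enough to deprotonate next to the sulfone.

Step 6
Reactants: 7 but-2-yn-1-ol
Product: 8 (Z)-but-2-en-1-ol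
Conditions: H2 (1 atm), Pd/CaCO3 poisoned with Pb(OAc)2 (Lindlar catalyst), quinoline, Et2O, 0 °C
Reagents that add atoms: none
Why: Lindlar semi-hydrogenation adds H2 syn to the alkyne and should stop at the (Z)-alkene.

Step 7
Reactants: 8 (Z)-but-2-en-1-ol
Product: 9 [(2R,3S)-3-methyloxiran-2-yl]methanol
Conditions: Ti(OiPr)4, D-(−)-diisopropyl tartrate, t-BuOOH, 4 Å molecular sieves, CH2Cl2, −20 °C
Reagents that add atoms: tert-butyl hydroperoxide, CC(C)(C)OO
Why: Sharpless asymmetric epoxidation; the D-(−)-tartrate complex should deliver oxygen to the face giving the (2R,3S)-epoxide with the cis geometry retained, which sets C11 and the C10 centre that is inverted later.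

Step 8
Reactants: 9 [(2R,3S)-3-methyloxiran-2-yl]methanol
Product: 10 [(2R,3S)-3-methyloxiran-2-yl]methyl trifluoromethanesulfonate
Conditions: Tf2O, 2,6-lutidine, CH2Cl2, −78 °C; used at once as a cold solution
Reagents that add atoms: trifluoromethanesulfonic anhydride, O=S(=O)(OS(=O)(=O)C(F)(F)F)C(F)(F)F
Why: O-Triflation of the primary alcohol at low temperature with a hindered base leaves the epoxide intact and gives an electrophile reactive enough to be alkylated at −78 °C.

Step 9
Reactants: 6 hydroxy sulfone; 10 epoxy triflate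
Product: 12 sulfonyl tetrahydrofuran alcohol (13 carrying PhSO2 on C8; both C8 epimers), via C-alkylated epoxy alcohol 11 (not isolated)
Conditions: n-BuLi (2.05 equiv), THF, −78 °C; 10 (1.2 equiv), −78 °C; then CSA (2.3 equiv), −78 °C → rt, same flask
Reagents that add atoms: none
Why: Double deprotonation gives the β-oxido α-sulfonyl carbanion, whose carbon displaces the primary triflate (SN2) to form C8–C9 and place the epoxide three atoms from O7; protonation with CSA then triggers anti opening of the epoxide by O7 at its nearer carbon, forming O–C10. The closest known reaction types are C-alkylation of hydroxy sulfone dianions with triflates and the acid-catalysed epoxy alcohol cyclisation of polyether synthesis. The tetrahydrofuran closes in the 5-exo-tet mode, preferred over 6-endo because neither epoxide carbon is cation-stabilised. C7 keeps the D-galactal configuration, C10 is set by inversion of the (R)-epoxide carbon, which places its substituent cis to that at C7, and C11 keeps the (S)-configuration of the epoxide; C8 forms as an epimer mixture that step 10 erases. The step needs C- over O-alkylation, triflate over epoxide attack by the carbanion, and oxygen over carbanion attack on the epoxide; the more nucleophilic carbanion, the low temperature and the acid quench before warming (which removes any carbanion) should secure these.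

Step 10
Reactants: 12 sulfonyl tetrahydrofuran alcohol
Product: 13 (1S)-1-[(2S,5R)-5-[(4S,5R)-2,2-dimethyl-5-(prop-2-en-1-yl)-1,3-dioxolan-4-yl]oxolan-2-yl]ethan-1-ol
Conditions: Na/Hg (6 % Na), Na2HPO4, MeOH/THF, −20 °C
Reagents that add atoms: none
Why: Reductive desulfonylation by electron transfer cleaves the C8–S bond and methanol protonates C8; loss of the ring oxygen would be the reverse of a 5-endo closure, poorly aligned in the ring, and protonation in the buffered protic medium at low temperature should outrun it.

Step 11
Reactants: 13 tetrahydrofuran alcohol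
Product: 14 C3 aldehyde (13 with the vinyl group cut to CH=O; stereocentres as in 13)
Conditions: O3, CH2Cl2, −78 °C; then PPh3, −78 °C → rt
Reagents that add atoms: ozone, [O-][O+]=O
Why: Ozonolysis with reductive work-up cleaves the only C=C present to the aldehyde; the free secondary hydroxyl, the acetal and the ether are inert.

Step 12
Reactants: 14 C3 aldehyde
Product: 15 methyl (Z)-enoate (C1–C12 chain, free C11 hydroxyl; stereocentres as in 13)
Conditions: (CF3CH2O)2P(O)CH2CO2Me, KN(SiMe3)2, 18-crown-6, THF, −78 °C
Reagents that add atoms: methyl bis(2,2,2-trifluoroethyl)phosphonoacetate, COC(=O)CP(=O)(OCC(F)(F)F)OCC(F)(F)F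
Why: Still–Gennari olefination: fast elimination from the kinetic adduct of the electron-poor phosphonate should give the (Z)-enoate, and the cold, non-equilibrating conditions avoid β-elimination of the β-alkoxy aldehyde.

Step 13
Reactants: 15 methyl (Z)-enoate; 16 3-(4-methoxyphenyl)propiolic acid
Product: 17 C11 3-(4-methoxyphenyl)propiolate of 15
Conditions: DCC, DMAP (cat.), CH2Cl2, 0 °C → rt
Reagents that add atoms: none
Why: Steglich esterification acylates the only free hydroxyl with retention at C11; carrying the cinnamate as its alkyne avoids Z/E drift during acyl transfer.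

Step 14
Reactants: 17 aryl propiolate
Product: 18 (Z)-4-methoxycinnamate (acetonide, methyl (Z)-enoate; stereocentres as in 13)
Conditions: H2 (1 atm), Pd/CaCO3 poisoned with Pb(OAc)2 (Lindlar catalyst), quinoline, EtOAc, rt, stopped after one equivalent of H2
Reagents that add atoms: none
Why: Lindlar semi-hydrogenation (syn addition) converts the aryl alkynoate into the (Z)-cinnamate; the conjugated (Z)-enoate should not be reduced on the poisoned catalyst.

Step 15
Reactants: 18 (Z)-4-methoxycinnamate
Product: 19 target
Conditions: AcOH/H2O (4:1), 60 °C; concentrate from toluene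
Reagents that add atoms: none
Why: Aqueous acid hydrolyses the dioxolane and the freed C5 hydroxyl lactonises onto the (Z)-ester (six-membered ring; the C6 hydroxyl would need a seven-membered ring), giving the dihydropyranone with the C6 hydroxyl free.

**Compound list**

1 | D-galactal (1,5-anhydro-2-deoxy-D-lyxo-hex-1-enitol) | OC[C@H]1OC=C[C@@H](O)[C@H]1O | starting material
2 | 6-O-(p-tolylsulfonyl)-D-galactal | Cc1ccc(cc1)S(=O)(=O)OC[C@H]1OC=C[C@@H](O)[C@H]1O | intermediate
3 | 3,4-O-isopropylidene-6-O-(p-tolylsulfonyl)-D-galactal | Cc1ccc(cc1)S(=O)(=O)OC[C@H]1OC=C[C@H]2OC(C)(C)O[C@@H]12 | intermediate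
4 | 6-deoxy-3,4-O-isopropylidene-6-(phenylsulfonyl)-D-galactal | O=S(=O)(C[C@H]1OC=C[C@H]2OC(C)(C)O[C@@H]12)c1ccccc1 | intermediate
5 | 2,6-dideoxy-3,4-O-isopropylidene-6-(phenylsulfonyl)-D-lyxo-hexopyranose (anomer mixture) | O=S(=O)(C[C@H]1OC(O)C[C@H]2OC(C)(C)O[C@@H]12)c1ccccc1 | intermediate
6 | (1S)-1-[(4S,5R)-2,2-dimethyl-5-(prop-2-en-1-yl)-1,3-dioxolan-4-yl]-2-(phenylsulfonyl)ethan-1-ol | C=CC[C@H]1OC(C)(C)O[C@H]1[C@H](O)CS(=O)(=O)c1ccccc1 | intermediate
7 | but-2-yn-1-ol | CC#CCO | starting material
8 | (Z)-but-2-en-1-ol | C/C=C\CO | intermediate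
9 | [(2R,3S)-3-methyloxiran-2-yl]methanol | OC[C@H]1O[C@H]1C | intermediate
10 | [(2R,3S)-3-methyloxiran-2-yl]methyl trifluoromethanesulfonate | FC(F)(F)S(=O)(=O)OC[C@H]1O[C@H]1C | intermediate
11 | C-alkylated epoxy alcohol: 6 carrying the [(2R,3S)-3-methyloxiran-2-yl]methyl group on the sulfonyl carbon (both epimers there; not isolated) | C=CC[C@H]1OC(C)(C)O[C@H]1[C@H](O)C(C[C@H]1O[C@H]1C)S(=O)(=O)c1ccccc1 | intermediate
12 | sulfonyl tetrahydrofuran alcohol: 13 carrying a phenylsulfonyl group on ring carbon C8, next to the dioxolanyl-bearing C7 (both C8 epimers; other centres arranged as in 13) | C=CC[C@H]1OC(C)(C)O[C@H]1[C@H]1C(S(=O)(=O)c2ccccc2)C[C@@H]([C@H](C)O)O1 | intermediate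
13 | (1S)-1-[(2S,5R)-5-[(4S,5R)-2,2-dimethyl-5-(prop-2-en-1-yl)-1,3-dioxolan-4-yl]oxolan-2-yl]ethan-1-ol (2,5-cis ring) | C=CC[C@H]1OC(C)(C)O[C@H]1[C@H]1CC[C@@H]([C@H](C)O)O1 | intermediate
14 | C3 aldehyde: 13 with the allyl group shortened to CH2–CH=O (stereocentres as in 13) | O=CC[C@H]1OC(C)(C)O[C@H]1[C@H]1CC[C@@H]([C@H](C)O)O1 | intermediate
15 | methyl (Z)-enoate: 14 extended at the aldehyde to CH=CH–CO2Me, Z (stereocentres as in 13) | COC(=O)/C=C\C[C@H]1OC(C)(C)O[C@H]1[C@H]1CC[C@@H]([C@H](C)O)O1 | intermediate
16 | 3-(4-methoxyphenyl)propiolic acid | COc1ccc(cc1)C#CC(=O)O | starting material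
17 | 15 esterified at the C11 hydroxyl with 16 (aryl propiolate) | COC(=O)/C=C\C[C@H]1OC(C)(C)O[C@H]1[C@H]1CC[C@@H]([C@H](C)OC(=O)C#Cc2ccc(OC)cc2)O1 | intermediate
18 | 17 with the alkyne reduced to the (Z)-alkene [(Z)-4-methoxycinnamate] | COC(=O)/C=C\C[C@H]1OC(C)(C)O[C@H]1[C@H]1CC[C@@H]([C@H](C)OC(=O)/C=C\c2ccc(OC)cc2)O1 | intermediate
19 | target: (S)-1-[(2S,5R)-5-[(S)-hydroxy[(R)-6-oxo-3,6-dihydro-2H-pyran-2-yl]methyl]oxolan-2-yl]ethyl (Z)-3-(4-methoxyphenyl)prop-2-enoate | COc1ccc(/C=C\C(=O)O[C@@H](C)[C@@H]2CC[C@H]([C@H](O)[C@H]3CC=CC(=O)O3)O2)cc1 | target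

**Step count and risks**

Total steps: 15. Longest linear sequence: 12 steps (steps 1–5 and 9–15, from D-galactal).

Step 9. What may go wrong: after the first alkylation a proton may shift from C8 to leftover base and the new carbanion may attack the epoxide (three-membered carbocycle); the alkoxide may be O-alkylated; the β-oxido sulfone may fragment by retro-addition on warming; or ring closure may stall. Fallback, setting out from 6: silylation (Et3SiCl, imidazole, DMF) gives the triethylsilyl ether F1. Single deprotonation (n-BuLi, 1.05 equiv, THF, −78 °C) and alkylation with 10 give the silyl-protected epoxy sulfone F2, so that C–C bond formation happens with no free alkoxide. HF·pyridine in THF then removes the silyl group and the freed hydroxyl closes onto the epoxide under the same acidic conditions. The sequence comes back to the route at 12.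

Step 10. What may go wrong: the reduced C8 may expel the ring oxygen (reductive ring opening to an alkenol) faster than it is protonated. Fallback, setting out from 12: ozonolysis with NaBH4 work-up (O3, CH2Cl2/MeOH, −78 °C; NaBH4) gives the sulfonyl diol F3, which has no alkene. Raney Ni in EtOH at reflux then removes the sulfonyl group by hydrogenolysis on the metal surface, without a free carbanion, to give the diol F4. Selective oxidation of the primary alcohol (TEMPO, PhI(OAc)2, CH2Cl2) comes back to the route at 14.

Step 3. What may go wrong: substitution at C6 is slow because the cis-fused dioxolane sits on the same face, and with the weakly nucleophilic sulfinate O-alkylation or decomposition of the enol ether on long heating may take over. Fallback, setting out from 3: hydration as in step 4 (Ph3P·HBr cat., THF/H2O) gives the tosyl lactol F5. Wittig methylenation with excess Ph3P=CH2 olefinates the aldehyde, and the liberated C7 alkoxide displaces the neighbouring tosylate, giving the epoxy alkene F6. Opening of this unhindered terminal epoxide at CH2 with PhSO2Na (DMF/H2O, 80 °C) comes back to the route at 6.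

Further compounds
F1 | step 9 | triethylsilyl ether of 6 | C=CC[C@H]1OC(C)(C)O[C@H]1[C@H](O[Si](CC)(CC)CC)CS(=O)(=O)c1ccccc1
F2 | step 9 | silyl-protected epoxy sulfone (F1 alkylated on the sulfonyl carbon with the epoxybutyl group of 10) | C=CC[C@H]1OC(C)(C)O[C@H]1[C@H](O[Si](CC)(CC)CC)C(C[C@H]1O[C@H]1C)S(=O)(=O)c1ccccc1
F3 | step 10 | sulfonyl diol (12 with the vinyl group cut to CH2OH) | OCC[C@H]1OC(C)(C)O[C@H]1[C@H]1C(S(=O)(=O)c2ccccc2)C[C@@H]([C@H](C)O)O1
F4 | step 10 | diol (F3 without the sulfonyl group) | OCC[C@H]1OC(C)(C)O[C@H]1[C@H]1CC[C@@H]([C@H](C)O)O1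
F5 | step 3 | 2-deoxy-3,4-O-isopropylidene-6-O-(p-tolylsulfonyl)-D-lyxo-hexopyranose (tosyl lactol) | Cc1ccc(cc1)S(=O)(=O)OC[C@H]1OC(O)C[C@H]2OC(C)(C)O[C@@H]12
F6 | step 3 | epoxy alkene: (4R,5R)-2,2-dimethyl-4-(prop-2-en-1-yl)-5-[(2R)-oxiran-2-yl]-1,3-dioxolane | C=CC[C@H]1OC(C)(C)O[C@H]1[C@H]1CO1
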